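**Retrosynthetic overview**
1. The target 16 comes from hydrogenolysis of two benzyl ethers of hemiketal 15, which comes from stereoretentive C–B oxidation of boronate 14.
2. Boronate 14 comes from copper-catalysed enantioselective conjugate borylation of the achiral chromone 13; this sets the only stereocentre (C2).
3. Chromone 13 is disconnected at the C2–CH2 bond: the lithiated 6-methyl group of 4-benzyloxy-6-methyl-2-pyranone 11 adds to 2-sulfonylchromone 9 with loss of sulfinate.
4. Sulfone 9 comes from the o-hydroxyacetophenone 6 by CS2 annulation, S-methylation and oxidation; the aryl ketone 5 comes from acyltransferase-catalysed C-acetylation of 5-isopentylresorcinol 4, itself from Kumada coupling and demethylation.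
5. Ring order: the benzene ring and the 2-pyranone ring are bought intact; the chromone ring is closed in step 5; its C2=C3 bond is converted into the hemiketal chromanone ring in steps 10–11.

Assumption: the C2 hemiketal keeps its configuration only under cold, neutral handling (acid or base opens the ring), so it is unveiled in the last two steps; the QuinoxP* enantiomer that gives the (2R)-boronate is chosen by trial.

**Step 1**
Reactants: 1 1-bromo-3,5-dimethoxybenzene; 2 (3-methylbutyl)magnesium bromide
Product: 3 1,3-dimethoxy-5-(3-methylbutyl)benzene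
Conditions: NiCl2(dppp) (2 mol%), Et2O/THF, 0 °C to reflux
Reagents that add atoms: none
Why: Kumada–Corriu cross-coupling of a primary alkyl Grignard reagent with an aryl bromide, in which the chelating diphosphine suppresses β-hydride elimination.

**Step 2**
Reactants: 3 1,3-dimethoxy-5-(3-methylbutyl)benzene
Product: 4 5-(3-methylbutyl)benzene-1,3-diol
Conditions: BBr3 (3 equiv), CH2Cl2, −78 °C to rt; then H2O
Reagents that add atoms: none
Why: Lewis-acid cleavage of aryl methyl ethers (BBr3 demethylation) on a substrate with no other sensitive group.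

**Step 3**
Reactants: 4 5-(3-methylbutyl)benzene-1,3-diol
Product: 5 1-[2,4-dihydroxy-6-(3-methylbutyl)phenyl]ethan-1-one
Conditions: acyltransferase (C-acyltransferase from Pseudomonas protegens, recombinant cell-free extract), isopropenyl acetate (5 equiv), KH2PO4/K2HPO4 buffer pH 7.5, 10% DMSO, 35 °C, 24 h
Reagents that add atoms: isopropenyl acetate CC(=C)OC(C)=O
Why: Enzymatic Friedel–Crafts C-acylation, in which the acyltransferase passes the acetyl group through an acyl-enzyme to the ring carbon ortho to one hydroxyl and para to the other, with no O-acylation or diacylation.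

**Step 4**
Reactants: 5 1-[2,4-dihydroxy-6-(3-methylbutyl)phenyl]ethan-1-one
Product: 6 1-[4-(benzyloxy)-2-hydroxy-6-(3-methylbutyl)phenyl]ethan-1-one
Conditions: BnBr (1.05 equiv), K2CO3 (1.2 equiv), acetone, reflux
Reagents that add atoms: benzyl bromide BrCc1ccccc1
Why: Williamson ether synthesis that is regioselective because the 2-hydroxyl is tied up in a hydrogen bond to the ketone, so only the 4-hydroxyl is alkylated.

**Step 5**
Reactants: 6 1-[4-(benzyloxy)-2-hydroxy-6-(3-methylbutyl)phenyl]ethan-1-one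
Product: 7 7-(benzyloxy)-4-hydroxy-5-(3-methylbutyl)-2H-chromene-2-thione
Conditions: KOtBu (3 equiv), CS2 (1.5 equiv), THF, 0 °C to rt; then 1 M HCl
Reagents that add atoms: carbon disulfide S=C=S
Why: Enolate dithiocarboxylation followed by ring closure of the phenoxide onto the dithioate with loss of hydrosulfide, the standard annulation of o-hydroxyacetophenones to the pyranone-thione ring.

**Step 6**
Reactants: 7 7-(benzyloxy)-4-hydroxy-5-(3-methylbutyl)-2H-chromene-2-thione
Product: 8 7-(benzyloxy)-5-(3-methylbutyl)-2-(methylsulfanyl)-4H-chromen-4-one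
Conditions: MeI (1.2 equiv), K2CO3 (1.5 equiv), acetone, rt
Reagents that add atoms: iodomethane CI
Why: S-alkylation of the soft thione sulfur, which fixes the 4-oxo (chromone) tautomer.

**Step 7**
Reactants: 8 7-(benzyloxy)-5-(3-methylbutyl)-2-(methylsulfanyl)-4H-chromen-4-one
Product: 9 7-(benzyloxy)-2-(methanesulfonyl)-5-(3-methylbutyl)-4H-chromen-4-one
Conditions: mCPBA (2.3 equiv), CH2Cl2, 0 °C to rt
Reagents that add atoms: 3-chloroperoxybenzoic acid OOC(=O)c1cccc(Cl)c1
Why: Peracid oxidation of the sulfide to the sulfone, which leaves the electron-poor chromone double bond and the benzyl ether untouched and turns C2 into a strong Michael acceptor with a leaving group.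

**Step 8**
Reactants: 10 4-hydroxy-6-methyl-2H-pyran-2-one
Product: 11 4-(benzyloxy)-6-methyl-2H-pyran-2-one
Conditions: BnOH (1.2 equiv), PPh3, DIAD, THF, 0 °C to rt
Reagents that add atoms: benzyl alcohol OCc1ccccc1
Why: Mitsunobu O-alkylation, for which the acidic 4-hydroxyl (pKa about 5) is an ideal pronucleophile and which avoids C3-alkylation.

**Step 9**
Reactants: 11 4-(benzyloxy)-6-methyl-2H-pyran-2-one; 9 7-(benzyloxy)-2-(methanesulfonyl)-5-(3-methylbutyl)-4H-chromen-4-one
Product: 13 7-(benzyloxy)-2-{[4-(benzyloxy)-2-oxo-2H-pyran-6-yl]methyl}-5-(3-methylbutyl)-4H-chromen-4-one, via pyranonylmethyllithium 12 (not isolated)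
Conditions: 11 (2.2 equiv), LiN(SiMe3)2 (2.2 equiv), THF, −78 °C, 45 min; then 9 (1.0 equiv), −78 to −30 °C; AcOH quench
Reagents that add atoms: none
Why: Conjugate addition–elimination of the vinylogous lithium enolate at C2 of the sulfonylchromone with loss of methanesulfinate, the second equivalent of anion absorbing the acidic CH2 proton of the product.

**Step 10**
Reactants: 13 7-(benzyloxy)-2-{[4-(benzyloxy)-2-oxo-2H-pyran-6-yl]methyl}-5-(3-methylbutyl)-4H-chromen-4-one
Product: 14 (2R)-7-(benzyloxy)-2-{[4-(benzyloxy)-2-oxo-2H-pyran-6-yl]methyl}-5-(3-methylbutyl)-2-(4,4,5,5-tetramethyl-1,3,2-dioxaborolan-2-yl)-2,3-dihydro-4H-chromen-4-one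
Conditions: CuCl (5 mol%), QuinoxP* (6 mol%; ligand enantiomer chosen for the 2R product), NaOtBu (7 mol%), B2pin2 (1.3 equiv), MeOH (2 equiv), THF, 0 °C
Reagents that add atoms: bis(pinacolato)diboron CC1(C)OB(OC1(C)C)B1OC(C)(C)C(C)(C)O1
Why: Copper-catalysed enantioselective conjugate borylation, in which the chiral bisphosphine boryl complex of monovalent copper adds boron to one face of the chromone C2=C3 bond and methanol protonates the enolate, so the catalyst sets C2.

**Step 11**
Reactants: 14 (2R)-boronate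
Product: 15 (2R)-7-(benzyloxy)-2-{[4-(benzyloxy)-2-oxo-2H-pyran-6-yl]methyl}-2-hydroxy-5-(3-methylbutyl)-2,3-dihydro-4H-chromen-4-one
Conditions: 30% aq. H2O2 (3 equiv), THF/pH 7 buffer (NaH2PO4/Na2HPO4), 0 °C, 1 h; cold neutral work-up, used crude
Reagents that add atoms: hydrogen peroxide OO
Why: Boronate oxidation by 1,2-migration of C2 from boron to oxygen, which proceeds with retention of configuration, while the neutral buffer avoids base-induced opening of the new hemiketal.

**Step 12**
Reactants: 15 (2R)-bis(benzyl) hemiketal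
Product: 16 (2R)-2,7-dihydroxy-2-[(4-hydroxy-2-oxo-2H-pyran-6-yl)methyl]-5-(3-methylbutyl)-2,3-dihydro-4H-chromen-4-one
Conditions: H2 (1 atm), 10% Pd/C, EtOAc, 0 °C, 1–2 h; filter, evaporate cold
Reagents that add atoms: none
Why: Catalytic hydrogenolysis cleaves only the two O–CH2Ph bonds under neutral conditions, so no bond to C2 is touched and the hemiketal configuration is kept.

**Compound list**
1 | 1-bromo-3,5-dimethoxybenzene | COc1cc(Br)cc(OC)c1 | starting material
2 | (3-methylbutyl)magnesium bromide | CC(C)CC[Mg]Br | starting material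
3 | 1,3-dimethoxy-5-(3-methylbutyl)benzene | COc1cc(CCC(C)C)cc(OC)c1 | intermediate
4 | 5-(3-methylbutyl)benzene-1,3-diol | CC(C)CCc1cc(O)cc(O)c1 | intermediate
5 | 1-[2,4-dihydroxy-6-(3-methylbutyl)phenyl]ethan-1-one | CC(=O)c1c(O)cc(O)cc1CCC(C)C | intermediate
6 | 1-[4-(benzyloxy)-2-hydroxy-6-(3-methylbutyl)phenyl]ethan-1-one | CC(=O)c1c(O)cc(OCc2ccccc2)cc1CCC(C)C | intermediate
7 | 7-(benzyloxy)-4-hydroxy-5-(3-methylbutyl)-2H-chromene-2-thione | CC(C)CCc1cc(OCc3ccccc3)cc2c1C(O)=CC(=S)O2 | intermediate
8 | 7-(benzyloxy)-5-(3-methylbutyl)-2-(methylsulfanyl)-4H-chromen-4-one | CC(C)CCc1cc(OCc3ccccc3)cc2c1C(=O)C=C(SC)O2 | intermediate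
9 | 7-(benzyloxy)-2-(methanesulfonyl)-5-(3-methylbutyl)-4H-chromen-4-one | CC(C)CCc1cc(OCc3ccccc3)cc2c1C(=O)C=C(S(C)(=O)=O)O2 | intermediate
10 | 4-hydroxy-6-methyl-2H-pyran-2-one | Cc1cc(O)cc(=O)o1 | starting material
11 | 4-(benzyloxy)-6-methyl-2H-pyran-2-one | Cc1cc(OCc2ccccc2)cc(=O)o1 | intermediate
12 | {[4-(benzyloxy)-2-oxo-2H-pyran-6-yl]methyl}lithium (pyranonylmethyllithium) | [Li]CC1=CC(OCc2ccccc2)=CC(=O)O1 | intermediate
13 | 7-(benzyloxy)-2-{[4-(benzyloxy)-2-oxo-2H-pyran-6-yl]methyl}-5-(3-methylbutyl)-4H-chromen-4-one | CC(C)CCc1cc(OCc3ccccc3)cc2c1C(=O)C=C(Cc1cc(OCc3ccccc3)cc(=O)o1)O2 | intermediate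
14 | (2R)-7-(benzyloxy)-2-{[4-(benzyloxy)-2-oxo-2H-pyran-6-yl]methyl}-5-(3-methylbutyl)-2-(4,4,5,5-tetramethyl-1,3,2-dioxaborolan-2-yl)-2,3-dihydro-4H-chromen-4-one | CC(C)CCc1cc(OCc3ccccc3)cc2c1C(=O)C[C@@](B3OC(C)(C)C(C)(C)O3)(Cc1cc(OCc3ccccc3)cc(=O)o1)O2 | intermediate
15 | (2R)-7-(benzyloxy)-2-{[4-(benzyloxy)-2-oxo-2H-pyran-6-yl]methyl}-2-hydroxy-5-(3-methylbutyl)-2,3-dihydro-4H-chromen-4-one | CC(C)CCc1cc(OCc3ccccc3)cc2c1C(=O)C[C@@](O)(Cc1cc(OCc3ccccc3)cc(=O)o1)O2 | intermediate
16 | (2R)-2,7-dihydroxy-2-[(4-hydroxy-2-oxo-2H-pyran-6-yl)methyl]-5-(3-methylbutyl)-2,3-dihydro-4H-chromen-4-one | CC(C)CCc1cc(O)cc2c1C(=O)C[C@@](O)(Cc1cc(O)cc(=O)o1)O2 | target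

**Totals**
Total steps: 12. Longest linear sequence: 11 (steps 1–7, then 9–12); step 8 is the side branch.

**Three steps most likely to fail**

Step 10, the conjugate borylation. The acceptor carbon is tetrasubstituted and oxygen-bearing, the neighbouring CH2 is acidic, and the alkoxide can open the ring through a retro-oxa-Michael path, so low turnover or eroded ee are possible. The fallback sets out from 13 and splits the formal hydration into reduction and C–H oxygenation. A copper hydride conjugate reduction (Cu(OAc)2, (S)-DTBM-SEGPHOS, (EtO)2MeSiH, t-BuOH, toluene, 0 °C) gives (2R)-7-(benzyloxy)-2-{[4-(benzyloxy)-2-oxo-2H-pyran-6-yl]methyl}-5-(3-methylbutyl)-2,3-dihydro-4H-chromen-4-one F1. Its C2–H bond is then hydroxylated with retention (oxygen rebound) by a cytochrome P450 monooxygenase of the flavanone 2-hydroxylase type in a whole-cell biotransformation under air. This comes back to the route at 15.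

Step 9, the addition–elimination coupling. The sulfone may hydrolyse or the stabilised anion may react sluggishly or at the wrong site. The fallback sets out from 11 and 8. Compound 11 is lithiated as before to 12 and transmetalated with ZnBr2 to {[4-(benzyloxy)-2-oxo-2H-pyran-6-yl]methyl}zinc bromide F2. F2 is cross-coupled with the thioether 8 using Pd(PPh3)4 in THF at 50 °C, where zerovalent palladium inserts into the C2–S bond. This replaces the anionic substitution on the sulfone by a near-neutral catalytic coupling and comes back at 13.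

Step 3, the enzymatic C-acetylation. The lipophilic 5-isopentyl substrate may be poorly accepted or poorly soluble. The fallback sets out from 4 and uses a Hoesch acylation (MeCN, ZnCl2, HCl gas, Et2O, 0 °C), which precipitates 1-[2,4-dihydroxy-6-(3-methylbutyl)phenyl]ethan-1-iminium chloride F3. Hydrolysis in hot water comes back at 5.

**Further compounds**
F1 | step 10 | (2R)-7-(benzyloxy)-2-{[4-(benzyloxy)-2-oxo-2H-pyran-6-yl]methyl}-5-(3-methylbutyl)-2,3-dihydro-4H-chromen-4-one | CC(C)CCc1cc(OCc3ccccc3)cc2c1C(=O)C[C@@H](Cc1cc(OCc3ccccc3)cc(=O)o1)O2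
F2 | step 9 | {[4-(benzyloxy)-2-oxo-2H-pyran-6-yl]methyl}zinc bromide | Br[Zn]CC1=CC(OCc2ccccc2)=CC(=O)O1
F3 | step 3 | 1-[2,4-dihydroxy-6-(3-methylbutyl)phenyl]ethan-1-iminium chloride | CC(=[NH2+])c1c(O)cc(O)cc1CCC(C)C.[Cl-]
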